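**Retrosynthetic overview**
- The route rests on ring C: O1–C2–C3–C4(=O) is a β-aryloxy ketone, so C2 can be taken back to an acetal carbon and C3/C4 to an exocyclic enol ether. The C2–C3 bond and the (2S) centre are then made last by an O-to-C (Petasis–Ferrier-type) shift of a 2-aryl-4-methylene-1,3-benzodioxine under a chiral Brønsted acid.
- The enol acetal comes from methylenation of a 2-aryl-1,3-benzodioxin-4-one, itself the mixed acetal of salicylic acid 8 (ring A) and aldehyde 12 (ring B).
- Acid 8 comes from 2,4,6-trihydroxybenzoic acid: an aromatic Claisen shift places the allyl group at C3 and frees only the neighbouring oxygen, so that oxygen alone can become O1. Aldehyde 12 comes from 4-hydroxybenzaldehyde by ortho C-prenylation.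
- After ring C: reagent-controlled Shi epoxidation of the ring B prenyl group (the 8-allyl group is inert), cross-metathesis of 8-allyl to 8-prenyl, buffered desilylation.
- Ring order: rings A and B are bought as arenes; a temporary 1,3-dioxine ring (step 8); ring C (step 10); the oxirane (step 11).

Key step: step 10

Assumption: the sense of induction of the chiral acid in step 10 cannot be predicted, so the catalyst enantiomer that favours (2S) is assigned by a test reaction; the D-fructose-derived Shi ketone is taken to give the (R)-oxirane, as its spiro transition-state model predicts for a trisubstituted alkene.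

**Step 1**
Reactants: 1 2,4,6-trihydroxybenzoic acid; 2 allyl bromide
Product: 3 prop-2-enyl 2,4,6-trihydroxybenzoate
Conditions: KHCO3 (1.1 equiv), DMF, rt
Reagents that add atoms: none
Why: Carboxylate O-alkylation (SN2); hydrogencarbonate ionises only the carboxylic acid, so the phenols stay free, and the allyl ester can later be removed under neutral conditions.

**Step 2**
Reactants: 3 prop-2-enyl 2,4,6-trihydroxybenzoate
Product: 4 prop-2-enyl 2-hydroxy-4,6-bis(tert-butyldimethylsilyloxy)benzoate
Conditions: TBSCl (2.1 equiv), imidazole, CH2Cl2, 0 °C to rt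
Reagents that add atoms: tert-butyldimethylsilyl chloride, CC(C)(C)[Si](C)(C)Cl
Why: Silyl ether formation; the 4-OH and one ortho OH should react, while the remaining ortho OH, hydrogen-bonded to the ester carbonyl, should stay free (the two ortho positions are equivalent by symmetry).

**Step 3**
Reactants: 4 prop-2-enyl 2-hydroxy-4,6-bis(tert-butyldimethylsilyloxy)benzoate; 5 allyl alcohol
Product: 6 prop-2-enyl 2-(prop-2-enyloxy)-4,6-bis(tert-butyldimethylsilyloxy)benzoate
Conditions: PPh3, DIAD, THF, 0 °C to rt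
Reagents that add atoms: none
Why: Mitsunobu etherification of the one free phenol; the conditions are neutral, so the aryl silyl ethers are not cleaved or scrambled as they could be under carbonate alkylation.

**Step 4**
Reactants: 6 prop-2-enyl 2-(prop-2-enyloxy)-4,6-bis(tert-butyldimethylsilyloxy)benzoate
Product: 7 prop-2-enyl 3-allyl-2-hydroxy-4,6-bis(tert-butyldimethylsilyloxy)benzoate
Conditions: PhNEt2, 185 °C
Reagents that add atoms: none
Why: Aromatic Claisen rearrangement ([3,3]-sigmatropic shift); C3 is the only free ortho position, so the allyl group should land there and the oxygen it leaves becomes the single free phenol next to it.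

**Step 5**
Reactants: 7 prop-2-enyl 3-allyl-2-hydroxy-4,6-bis(tert-butyldimethylsilyloxy)benzoate
Product: 8 3-allyl-2-hydroxy-4,6-bis(tert-butyldimethylsilyloxy)benzoic acid
Conditions: Pd(PPh3)4 (5 mol%), morpholine, THF, rt; cold pH 5 buffer work-up
Reagents that add atoms: none
Why: Allyl ester cleavage through a π-allyl complex of zerovalent palladium, with morpholine as allyl acceptor (Tsuji–Trost deallylation); the C-allyl group has no leaving group and the silyl ethers see neither acid nor hydroxide.

**Step 6**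
Reactants: 9 4-hydroxybenzaldehyde; 10 prenyl bromide
Product: 11 4-hydroxy-3-(3-methylbut-2-enyl)benzaldehyde
Conditions: KOH, H2O, rt
Reagents that add atoms: none
Why: Ortho C-alkylation of a phenoxide in water, where hydrogen bonding to the phenoxide oxygen steers the allylic bromide to the ortho carbon; the O-prenyl ether by-product is removed by chromatography.

**Step 7**
Reactants: 11 4-hydroxy-3-(3-methylbut-2-enyl)benzaldehyde
Product: 12 4-(tert-butyldimethylsilyloxy)-3-(3-methylbut-2-enyl)benzaldehyde
Conditions: TBSCl, imidazole, DMF, rt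
Reagents that add atoms: tert-butyldimethylsilyl chloride, CC(C)(C)[Si](C)(C)Cl
Why: Silyl ether formation; capping the phenol stops it adding to the prenyl group under the later acidic steps while keeping ring B electron-rich.

**Step 8**
Reactants: 8 3-allyl-2-hydroxy-4,6-bis(tert-butyldimethylsilyloxy)benzoic acid; 12 4-(tert-butyldimethylsilyloxy)-3-(3-methylbut-2-enyl)benzaldehyde
Product: 14 rac-8-allyl-5,7-bis(tert-butyldimethylsilyloxy)-2-[4-(tert-butyldimethylsilyloxy)-3-(3-methylbut-2-enyl)phenyl]-4H-1,3-benzodioxin-4-one, via bis-silylated salicylate 13 (not isolated)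
Conditions: HMDS, THF, rt, evaporate; then 12, TMSOTf (0.2 equiv), CH2Cl2, −78 to −40 °C; pyridine quench
Reagents that add atoms: none
Why: Silyl triflate-promoted acetalisation of a bis-silylated hydroxy acid with an aldehyde: the silyl carboxylate adds to the activated aldehyde, the α-silyloxybenzyl ester ionises, and the neighbouring aryl silyl ether closes the six-membered acylal with loss of hexamethyldisiloxane; the new acetal centre is racemic and is erased in step 10.

**Step 9**
Reactants: 14 rac-8-allyl-5,7-bis(tert-butyldimethylsilyloxy)-2-[4-(tert-butyldimethylsilyloxy)-3-(3-methylbut-2-enyl)phenyl]-4H-1,3-benzodioxin-4-one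
Product: 15 rac-8-allyl-5,7-bis(tert-butyldimethylsilyloxy)-2-[4-(tert-butyldimethylsilyloxy)-3-(3-methylbut-2-enyl)phenyl]-4-methylidene-4H-1,3-benzodioxine
Conditions: Cp2TiMe2 (2.5 equiv), toluene, 65 °C, dark; filtration through basic alumina
Reagents that add atoms: dimethyltitanocene, C[Ti](C)(C1C=CC=C1)C1C=CC=C1
Why: Petasis methylenation of the lactone carbonyl through Cp2Ti=CH2 and an oxatitanacyclobutane; the reagent is non-basic and leaves the acetal, the silyl ethers and both alkenes alone.

**Step 10**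
Reactants: 15 rac-8-allyl-5,7-bis(tert-butyldimethylsilyloxy)-2-[4-(tert-butyldimethylsilyloxy)-3-(3-methylbut-2-enyl)phenyl]-4-methylidene-4H-1,3-benzodioxine
Product: 16 (2S)-8-allyl-5,7-bis(tert-butyldimethylsilyloxy)-2-[4-(tert-butyldimethylsilyloxy)-3-(3-methylbut-2-enyl)phenyl]chroman-4-one
Conditions: 3,3'-bis(2,4,6-triisopropylphenyl)-1,1'-binaphthyl-2,2'-diyl hydrogen phosphate (10 mol%, its enantiomer chosen for the (2S)-flavanone), 4 Å MS, toluene, −40 °C; Et3N quench
Reagents that add atoms: none
Why: Proposed new method: the phosphoric acid hydrogen-bonds to the enol-ether oxygen O3 and assists heterolysis of C2–O3, giving an O-aryl oxocarbenium ion at C2 (stabilised by the para-silyloxy ring B) and the enol of the ring A methyl ketone, both held on the chiral phosphate (P=O to the enol O–H, P–O− to C2); the enol carbon then attacks C2, forming C2–C3 and the C4 carbonyl irreversibly, and reversible C-protonation of the enol ether leads, after loss of the ketone, to the same cation, so both channels converge. The closest known reactions are the Lewis acid-promoted Petasis–Ferrier rearrangement of 4-methylene-1,3-dioxanes to tetrahydropyranones and the chiral phosphoric acid-catalysed aza-Petasis–Ferrier rearrangement of hemiaminal vinyl ethers; neither has been shown for an O,O-acetal under enantiocontrol. Ring C closes in a 6-(enolendo)-endo-trig mode at the oxocarbenium carbon, made easy by the ortho placement of O1 and the enol on ring A. Ionisation erases the acetal centre of 15, so the racemate converges and C2 is set only by the chiral anion, which must shield one face of the planar cation while delivering the hydrogen-bonded enol; the sense of induction is the unproven point. The step needs C- over O-recombination (O-return only regenerates 15, C-attack is the thermodynamic sink), no alkene capture of the cation (the C8 chain is a monosubstituted allyl group and a poor π-nucleophile, whereas a prenyl group there could close a chromane by Prins reaction, and the ring B prenyl group cannot reach C2) and no hydrolysis (molecular sieves).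

**Step 11**
Reactants: 16 (2S)-8-allyl-5,7-bis(tert-butyldimethylsilyloxy)-2-[4-(tert-butyldimethylsilyloxy)-3-(3-methylbut-2-enyl)phenyl]chroman-4-one
Product: 17 (2S)-8-allyl-5,7-bis(tert-butyldimethylsilyloxy)-2-{4-(tert-butyldimethylsilyloxy)-3-[((2R)-3,3-dimethyloxiran-2-yl)methyl]phenyl}chroman-4-one
Conditions: 1,2:4,5-di-O-isopropylidene-β-D-erythro-hexo-2,3-diulo-2,6-pyranose (D-fructose-derived Shi ketone, 0.3 equiv), Oxone (2KHSO5·KHSO4·K2SO4), K2CO3, Bu4NHSO4, Na2B4O7 buffer, MeCN–CH2(OMe)2–H2O, −5 °C
Reagents that add atoms: potassium peroxymonosulfate, [K+].[O-]S(=O)(=O)OO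
Why: Shi asymmetric epoxidation by the chiral dioxirane through a spiro transition state; the electron-rich trisubstituted alkene should react far faster than the monosubstituted 8-allyl group, and the oxirane carbon should be set (R) by the catalyst, independent of the remote C2 centre.

**Step 12**
Reactants: 17 (2S)-8-allyl-5,7-bis(tert-butyldimethylsilyloxy)-2-{4-(tert-butyldimethylsilyloxy)-3-[((2R)-3,3-dimethyloxiran-2-yl)methyl]phenyl}chroman-4-one
Product: 18 (2S)-5,7-bis(tert-butyldimethylsilyloxy)-2-{4-(tert-butyldimethylsilyloxy)-3-[((2R)-3,3-dimethyloxiran-2-yl)methyl]phenyl}-8-(3-methylbut-2-enyl)chroman-4-one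
Conditions: RuCl2(=CHPh)(PCy3)(H2IMes) (second-generation Grubbs catalyst, 5 mol%), 2-methyl-2-butene (co-solvent), CH2Cl2, 35 °C
Reagents that add atoms: 2-methyl-2-butene, CC=C(C)C
Why: Olefin cross-metathesis of an allylarene with excess 2-methyl-2-butene converts allyl into prenyl with loss of propene; the catalyst tolerates the oxirane, ketone and silyl ethers, and the trisubstituted product does not re-enter metathesis.

**Step 13**
Reactants: 18 (2S)-5,7-bis(tert-butyldimethylsilyloxy)-2-{4-(tert-butyldimethylsilyloxy)-3-[((2R)-3,3-dimethyloxiran-2-yl)methyl]phenyl}-8-(3-methylbut-2-enyl)chroman-4-one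
Product: 19 (2S)-2-{3-[((2R)-3,3-dimethyloxiran-2-yl)methyl]-4-hydroxyphenyl}-5,7-dihydroxy-8-(3-methylbut-2-enyl)chroman-4-one (CNP0324151.1)
Conditions: Bu4NF, AcOH (1:1), THF, 0 °C
Reagents that add atoms: none
Why: Fluoride-induced cleavage of the three aryl silyl ethers; acetic acid keeps the freed phenols protonated, so the 4'-phenoxide should not open the neighbouring oxirane and ring C should not open by E1cB, and no stereocentre is touched.

**Compound list**
1 | 2,4,6-trihydroxybenzoic acid | OC(=O)c1c(O)cc(O)cc1O | starting material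
2 | allyl bromide | C=CCBr | starting material
3 | prop-2-enyl 2,4,6-trihydroxybenzoate | C=CCOC(=O)c1c(O)cc(O)cc1O | intermediate
4 | prop-2-enyl 2-hydroxy-4,6-bis(tert-butyldimethylsilyloxy)benzoate | C=CCOC(=O)c1c(O)cc(O[Si](C)(C)C(C)(C)C)cc1O[Si](C)(C)C(C)(C)C | intermediate
5 | allyl alcohol | C=CCO | starting material
6 | prop-2-enyl 2-(prop-2-enyloxy)-4,6-bis(tert-butyldimethylsilyloxy)benzoate | C=CCOC(=O)c1c(OCC=C)cc(O[Si](C)(C)C(C)(C)C)cc1O[Si](C)(C)C(C)(C)C | intermediate
7 | prop-2-enyl 3-allyl-2-hydroxy-4,6-bis(tert-butyldimethylsilyloxy)benzoate | C=CCOC(=O)c1c(O)c(CC=C)c(O[Si](C)(C)C(C)(C)C)cc1O[Si](C)(C)C(C)(C)C | intermediate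
8 | 3-allyl-2-hydroxy-4,6-bis(tert-butyldimethylsilyloxy)benzoic acid | OC(=O)c1c(O)c(CC=C)c(O[Si](C)(C)C(C)(C)C)cc1O[Si](C)(C)C(C)(C)C | intermediate
9 | 4-hydroxybenzaldehyde | Oc1ccc(C=O)cc1 | starting material
10 | prenyl bromide | CC(C)=CCBr | starting material
11 | 4-hydroxy-3-(3-methylbut-2-enyl)benzaldehyde | CC(C)=CCc1cc(C=O)ccc1O | intermediate
12 | 4-(tert-butyldimethylsilyloxy)-3-(3-methylbut-2-enyl)benzaldehyde | CC(C)=CCc1cc(C=O)ccc1O[Si](C)(C)C(C)(C)C | intermediate
13 | trimethylsilyl 3-allyl-4,6-bis(tert-butyldimethylsilyloxy)-2-(trimethylsilyloxy)benzoate (not isolated) | C[Si](C)(C)OC(=O)c1c(O[Si](C)(C)C)c(CC=C)c(O[Si](C)(C)C(C)(C)C)cc1O[Si](C)(C)C(C)(C)C | intermediate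
14 | rac-8-allyl-5,7-bis(tert-butyldimethylsilyloxy)-2-[4-(tert-butyldimethylsilyloxy)-3-(3-methylbut-2-enyl)phenyl]-4H-1,3-benzodioxin-4-one | O=C1OC(c2ccc(O[Si](C)(C)C(C)(C)C)c(CC=C(C)C)c2)Oc2c(CC=C)c(O[Si](C)(C)C(C)(C)C)cc(O[Si](C)(C)C(C)(C)C)c12 | intermediate
15 | rac-8-allyl-5,7-bis(tert-butyldimethylsilyloxy)-2-[4-(tert-butyldimethylsilyloxy)-3-(3-methylbut-2-enyl)phenyl]-4-methylidene-4H-1,3-benzodioxine | C=C1OC(c2ccc(O[Si](C)(C)C(C)(C)C)c(CC=C(C)C)c2)Oc2c(CC=C)c(O[Si](C)(C)C(C)(C)C)cc(O[Si](C)(C)C(C)(C)C)c12 | intermediate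
16 | (2S)-8-allyl-5,7-bis(tert-butyldimethylsilyloxy)-2-[4-(tert-butyldimethylsilyloxy)-3-(3-methylbut-2-enyl)phenyl]chroman-4-one | C=CCc1c(O[Si](C)(C)C(C)(C)C)cc(O[Si](C)(C)C(C)(C)C)c2c1O[C@H](c1ccc(O[Si](C)(C)C(C)(C)C)c(CC=C(C)C)c1)CC2=O | intermediate
17 | (2S)-8-allyl-5,7-bis(tert-butyldimethylsilyloxy)-2-{4-(tert-butyldimethylsilyloxy)-3-[((2R)-3,3-dimethyloxiran-2-yl)methyl]phenyl}chroman-4-one | C=CCc1c(O[Si](C)(C)C(C)(C)C)cc(O[Si](C)(C)C(C)(C)C)c2c1O[C@H](c1ccc(O[Si](C)(C)C(C)(C)C)c(C[C@H]3OC3(C)C)c1)CC2=O | intermediate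
18 | (2S)-5,7-bis(tert-butyldimethylsilyloxy)-2-{4-(tert-butyldimethylsilyloxy)-3-[((2R)-3,3-dimethyloxiran-2-yl)methyl]phenyl}-8-(3-methylbut-2-enyl)chroman-4-one | CC(C)=CCc1c(O[Si](C)(C)C(C)(C)C)cc(O[Si](C)(C)C(C)(C)C)c2c1O[C@H](c1ccc(O[Si](C)(C)C(C)(C)C)c(C[C@H]3OC3(C)C)c1)CC2=O | intermediate
19 | (2S)-2-{3-[((2R)-3,3-dimethyloxiran-2-yl)methyl]-4-hydroxyphenyl}-5,7-dihydroxy-8-(3-methylbut-2-enyl)chroman-4-one | CC(C)=CCc1c(O)cc(O)c2c1O[C@H](c1ccc(O)c(C[C@H]3OC3(C)C)c1)CC2=O | target

**Step count**
Total: 13 steps. Longest linear sequence: 11 steps (steps 1–5, then 8–13); the ring B branch (steps 6–7) joins at step 8.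

**Steps most likely to fail**

Step 10 (proposed new method). The ion pair may close without useful face selection, and the enol ether may be lost to hydrolysis or to intermolecular capture of the cation. The fallback is known chemistry, sets out from 15 and returns at 16. Mild hydrolysis of 15 (PPTS, THF–H2O, rt) should give the acetophenone 1-[3-allyl-2-hydroxy-4,6-bis(tert-butyldimethylsilyloxy)phenyl]ethanone F1 together with aldehyde 12. The two would be recondensed (pyrrolidine, MeCN, 40 °C) through the 2'-hydroxychalcone (E)-1-[3-allyl-2-hydroxy-4,6-bis(tert-butyldimethylsilyloxy)phenyl]-3-[4-(tert-butyldimethylsilyloxy)-3-(3-methylbut-2-enyl)phenyl]prop-2-en-1-one F2, which should close by oxa-Michael addition to the racemic flavanone rac-16 F3. Kinetic resolution by asymmetric transfer hydrogenation (RhCl(Cp*)[(R,R)-TsDPEN], HCO2H–Et3N, EtOAc, rt, stopped near half conversion) should reduce the (2R)-ketone to the cis-(2R,4R)-flavan-4-ol F4 and leave (2S)-16, which is separated by chromatography.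

Step 8. The hindered, electron-rich acid may lose CO2 by protodecarboxylation, the electron-rich aldehyde may be activated too slowly, or the acid-labile acylal may reopen on isolation. The fallback sets out from 12 and returns at 14; it replaces direct condensation by transacetalisation of a preformed acetal. Aldehyde 12 would be converted (HC(OMe)3, PPTS cat., MeOH, rt) into the dimethyl acetal 4-(tert-butyldimethylsilyloxy)-1-(dimethoxymethyl)-3-(3-methylbut-2-enyl)benzene F5. This ionises far more readily than the aldehyde and would be combined with the bis-silylated salicylate 13 (from 8 and HMDS) under catalytic TMSOTf at −78 °C to give 14.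

Step 11. The carbonate buffer may open ring C by enolisation at C3 and β-elimination of the O1 phenoxide, eroding the C2 configuration, and aryl silyl ethers may be lost. The fallback sets out from 16 and returns at 17; it removes the acidic C3–H by a temporary change of oxidation level at C4. Reduction of 16 (NaBH4, THF–EtOH, 0 °C) should give the cis-(2S,4S)-flavan-4-ol F6. The same Shi epoxidation should then give the epoxy alcohol (2S,4S)-8-allyl-5,7-bis(tert-butyldimethylsilyloxy)-2-{4-(tert-butyldimethylsilyloxy)-3-[((2R)-3,3-dimethyloxiran-2-yl)methyl]phenyl}chroman-4-ol F7; any oxidation of the carbinol by the dioxirane would only lead on to 17. Dess–Martin periodinane (NaHCO3, CH2Cl2, 0 °C) would return the ketone 17.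

**Further compounds**
F1 | step 10 | 1-[3-allyl-2-hydroxy-4,6-bis(tert-butyldimethylsilyloxy)phenyl]ethanone | CC(=O)c1c(O)c(CC=C)c(O[Si](C)(C)C(C)(C)C)cc1O[Si](C)(C)C(C)(C)C
F2 | step 10 | (E)-1-[3-allyl-2-hydroxy-4,6-bis(tert-butyldimethylsilyloxy)phenyl]-3-[4-(tert-butyldimethylsilyloxy)-3-(3-methylbut-2-enyl)phenyl]prop-2-en-1-one | O=C(/C=C/c1ccc(O[Si](C)(C)C(C)(C)C)c(CC=C(C)C)c1)c1c(O)c(CC=C)c(O[Si](C)(C)C(C)(C)C)cc1O[Si](C)(C)C(C)(C)C
F3 | step 10 | rac-8-allyl-5,7-bis(tert-butyldimethylsilyloxy)-2-[4-(tert-butyldimethylsilyloxy)-3-(3-methylbut-2-enyl)phenyl]chroman-4-one | C=CCc1c(O[Si](C)(C)C(C)(C)C)cc(O[Si](C)(C)C(C)(C)C)c2c1OC(c1ccc(O[Si](C)(C)C(C)(C)C)c(CC=C(C)C)c1)CC2=O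
F4 | step 10 | (2R,4R)-8-allyl-5,7-bis(tert-butyldimethylsilyloxy)-2-[4-(tert-butyldimethylsilyloxy)-3-(3-methylbut-2-enyl)phenyl]chroman-4-ol | C=CCc1c(O[Si](C)(C)C(C)(C)C)cc(O[Si](C)(C)C(C)(C)C)c2c1O[C@@H](c1ccc(O[Si](C)(C)C(C)(C)C)c(CC=C(C)C)c1)C[C@H]2O
F5 | step 8 | 4-(tert-butyldimethylsilyloxy)-1-(dimethoxymethyl)-3-(3-methylbut-2-enyl)benzene | COC(OC)c1ccc(O[Si](C)(C)C(C)(C)C)c(CC=C(C)C)c1
F6 | step 11 | (2S,4S)-8-allyl-5,7-bis(tert-butyldimethylsilyloxy)-2-[4-(tert-butyldimethylsilyloxy)-3-(3-methylbut-2-enyl)phenyl]chroman-4-ol | C=CCc1c(O[Si](C)(C)C(C)(C)C)cc(O[Si](C)(C)C(C)(C)C)c2c1O[C@H](c1ccc(O[Si](C)(C)C(C)(C)C)c(CC=C(C)C)c1)C[C@@H]2O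
F7 | step 11 | (2S,4S)-8-allyl-5,7-bis(tert-butyldimethylsilyloxy)-2-{4-(tert-butyldimethylsilyloxy)-3-[((2R)-3,3-dimethyloxiran-2-yl)methyl]phenyl}chroman-4-ol | C=CCc1c(O[Si](C)(C)C(C)(C)C)cc(O[Si](C)(C)C(C)(C)C)c2c1O[C@H](c1ccc(O[Si](C)(C)C(C)(C)C)c(C[C@H]3OC3(C)C)c1)C[C@@H]2O
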